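# Proposed synthesis of CNP0361110.2 through an enantioselective carbenoid C–H insertion that turns a benzyl ether into flavanone C2

**Numbering used throughout**

- 1: 1-(2,4,6-trihydroxyphenyl)ethanone
- 2: 4-(benzyloxy)benzyl chloride
- 3: para mono-ether of 1
- 4: 2,4-bis-ether with one chelated hydroxyl
- 5: tris-ether methyl ketone
- 6: 2-bromo-4-chlorophenol
- 7: 2-bromo-1-tert-butoxy-4-chlorobenzene
- 8: deoxybenzoin
- 9: α-diazo deoxybenzoin (key-step precursor)
- 10: 2,3-cis chromanone (not isolated)
- 11: 2,3-trans chromanone (key-step product)
- 12: 1-(2,6-dihydroxy-4-methoxyphenyl)ethanone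
- 13: its mono-benzyl ether
- 14: enaminone (not isolated)
- 15: 5-benzyloxy-7-methoxychromone
- 16: chromon-2-ylzinc chloride (not isolated)
- 17: fully protected biflavonoid
- 18: target

## Analysis of the target

The target is a biflavonoid in which a 5,7-dihydroxyflavanone (rings A and C, with the 4-hydroxyphenyl ring B on C2) is bonded through C3 to C3′ of ring B′ of a 5-hydroxy-7-methoxyflavone (rings A′, C′ and B′, ring B′ carrying the 4′-hydroxyl). The only stereocentres are C2 (S) and C3 (R) of the flavanone; they are adjacent and trans, so both aryl groups sit equatorial on the half-chair of ring C. C3 is α to the C4 carbonyl and benzylic, so it epimerises easily and the trans arrangement is the thermodynamic one. C2 can be lost only by opening ring C, either by E1cB elimination to a 2′-hydroxychalcone or by ionisation of the C2–O1 bond assisted by the 4-oxygenated ring B, and base, strong Lewis acid and heat all promote this. The sensitive groups are five free phenols (two chelated to carbonyls), the single methyl ether at O7 of the flavone, which must be told apart from them, and the flavone enone. The hard points are the congested C3–C3′ bond, which joins a tertiary carbon to an arene carbon ortho to a phenol oxygen, and absolute control at C2 without endangering it later. The strategy rests on one feature: flavanone C2 is a benzylic carbon bound to O1 and to a 4-oxygenated phenyl ring, that is the methylene carbon of a 4-alkoxybenzyl ether on ring A, while C3 is the α-carbon of a deoxybenzoin (ring A–C4(=O)–C3–ring B′). The C2–C3 bond can therefore be made by inserting a carbenoid at C3 into a C–H bond of that ether.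

## Retrosynthetic reasoning

**18 from 17 (five O–C bonds).** All phenols except the O7 methyl ether are masked as ethers that a single boron Lewis acid removes: benzyl on flavone O5 and on O4 of ring B, 4-benzyloxybenzyl on O5 and O7 of ring A, and tert-butyl on the oxygen of ring B′. The oxygen of ring B′ must carry a group with no hydrogen on the atom bound to oxygen, because of the key step. An aryl ester would also meet this, but it was set aside for two reasons: it sits ortho to an enolisable benzylic carbon and can undergo O-to-C acyl shift in the basic steps, and its removal needs basic solvolysis on a flavanone that racemises by ring opening. The tert-butyl ether is inert to base and leaves together with the benzyl-type ethers. The forward step must cleave five ethers without ionising the C2–O1 bond.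

**17 from 11 and 15 (bond between C1′ of ring B′ and C2 of ring C′).** This cut separates the half holding both stereocentres from a flat, achiral heterocycle. It is chosen over building the pyrone on ring B′, because the classical flavone constructions need strong base or oxidants that a finished flavanone does not survive. Chromone 15 is metalated at C2, its most acidic position, to give zinc reagent 16, which couples with the aryl chloride of 11 under palladium catalysis. The forward step has to activate an aryl chloride para to an ether while leaving C2 and C3 alone.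

**11 from 9 (the C2–C3 bond, ring C).** This is the central disconnection. Loss of nitrogen from diazo ketone 9 gives a carbenoid at C3, which inserts into a benzylic C–H bond of one ortho 4-benzyloxybenzyl ether of ring A. That single step forms the C2–C3 bond, closes the pyranone and creates both stereocentres. The unused ortho ether and the para ether stay as protecting groups for O5 and O7, and the benzyl ether on the inserted group becomes the protected 4-hydroxyl of ring B. Cutting here keeps the C4 carbonyl at its final oxidation level and places the difficult C3–C3′ bond in the acyclic precursor, where it is an ordinary benzyl–aryl bond.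

**9 from 8 (the C=N2 unit).** The diazo group comes from diazo transfer to the activated methylene of deoxybenzoin 8. No skeletal bond is formed.

**8 from 5 and 7 (the CH2–aryl bond to ring B′).** The methylene–aryl bond is made by palladium-catalysed arylation of the enolate of methyl ketone 5 with aryl bromide 7. The more traditional cut between ring A and the carbonyl was rejected for three reasons. It needs hot Lewis acid, which no acid-labile ether survives. A benzyl ketone with a free ortho oxygen cyclodehydrates to a 2-arylbenzofuran. Alkylating three phenols after the deoxybenzoin exists would set O-alkylation against C-alkylation of its acidic methylene. In 5 the ethers are in place before any acidic methylene exists. The halogens are differentiated by design: bromine reacts in this step, and chlorine, inert to the catalyst used here, is kept as the handle for the later coupling.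

**5 from 4, 4 from 3, 3 from 1 and 2 (three O–CH2 bonds, one at a time).** The three hydroxyls of 1 differ: the para one is free and the most acidic, one ortho hydroxyl is free once the para oxygen is capped, and the last ortho hydroxyl is locked in a hydrogen bond to the carbonyl. Each is therefore etherified with one equivalent of 2 under the weakest base that reaches it, through 3 and 4 to 5. This costs two extra operations on cheap material, but a phloroglucinol-type phenoxide never meets an excess of the easily ionised 4-alkoxybenzyl chloride, which is the situation in which C-alkylation of the ring takes over. The forward steps must stop at the mono-ether, then at the bis-ether, and finally force the chelated hydroxyl.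

**7 from 6; 15 from 13 from 12.** Compound 7 is the tert-butyl ether of commercial phenol 6. Chromone 15 arises from commercial acetophenone 12 by mono-benzylation to 13 and one-carbon annulation.

## Alternatives that were turned down

**Alternative 1:** Biomimetic folding of a polyketide chain into the flavone half.
- Disconnection: C4a–C5 (ring A′) and O1–C2 (ring C′) of the flavone are cut, leading to the open-chain tetraketo ester A2.
- Forward key step: a magnesium alkoxide chelates the polycarbonyl chain, the future C4a methylene adds to the ester carbonyl in a Claisen condensation, the ring aromatises, and acid closes the pyrone to give bromoflavone A1.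
- For: two rings come from an acyclic precursor with the oxygen pattern built in. No protecting groups are needed on ring A′. Selective O7-methylation of A1 should be easy because O5–H is chelated.
- Against: it addresses the half of the molecule that any method makes easily and leaves the C3–C3′ bond and both stereocentres unsolved. A1 offers only an aryl bromide ortho to an ether, and attaching a preformed flavanone enolate there would be hindered and basic enough to open ring C. Chain A2 has four acidic methylenes and several competing folding modes, so the regiochemistry depends on chelation. Preparing A2 itself takes several polyanion acylations.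
- Comparison: Alternative 1 is stronger in needing no transition metal and no protection for the flavone ring A′. The chosen strategy offers a two-step chromone synthesis from a commercial acetophenone and spends its effort on the stereogenic half.

**Alternative 2:** Carbonylative annulation of an iodophenol with an alkyne.
- Disconnection: three bonds of ring C′ (C4a–C4, C4–C3, O1–C2) are cut, leading to iodoresorcinol A4, a one-carbon carbonyl source and aryl alkyne A5.
- Forward key step: zerovalent palladium inserts into the C–I bond, carbonylation gives an acylpalladium, coupling with the terminal alkyne gives an ynone, and a secondary amine promotes 6-endo addition of the ortho hydroxyl to give A3.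
- For: it is very convergent. The flavone is formed with the O7 methyl and a free O5–H already in place, since the two hydroxyls of A4 are equivalent. The regiochemistry of the flavone is fixed by construction.
- Against: alkyne A5 already contains the complete enantiopure trans-2,3-diaryl flavanone, so the route does not say how C2, C3 and the C3–C3′ bond are made. The key step exposes that flavanone to an amine base and heat, conditions under which C3–H is removed and ring C can open, eroding C2. 5-exo closure to an aurone competes. Installing the ethynyl group costs two more steps on a sensitive intermediate.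
- Comparison: Alternative 2 is stronger in not depending on the site of chromone metalation. The chosen strategy supplies the stereocentres and joins the halves in one non-basic operation.

**Alternative 3:** Ortho-quinone methide cycloaddition with a stilbene.
- Disconnection: O1–C2 and C3–C4 of flavanone ring C are cut, leading to salicyl alcohol A7 and (E)-stilbene A8, which already carries the flavone.
- Forward key step: a chiral phosphoric acid dehydrates A7 to the ortho-quinone methide and holds it by hydrogen bonding. A suprafacial [4+2] addition to the (E)-alkene gives the 2,3-trans flavan A6, with oxygen bonding to the carbon that bears the 4-benzyloxyphenyl group.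
- For: both stereocentres and their trans relationship are set directly by catalyst and alkene geometry. There is no epimerisation step and no diazo compound, and the convergence is complete.
- Against: A6 is a flavan, so C4 is a methylene and must then be oxidised to the ketone in a molecule with five benzyl ether methylenes and a doubly activated C2–H that are at least as oxidisable. This is the decisive flaw. Stilbene A8 is also a weak 2π partner, with no heteroatom donor and one aryl group carrying the electron-poor flavone and an ester. The quinone methide from a 3,5-dialkoxyphenol is strongly stabilised and can be trapped by its own precursor.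
- Comparison: Alternative 3 is stronger on direct catalyst control of both centres. The chosen strategy delivers ring C at the correct oxidation level, because the C4 carbonyl is the acceptor of the carbenoid, and needs catalyst control only at C2, since C3 equilibrates.

Key step: step 7

Assumption: the route is written for the enantiomer of Rh2(PTTL)4 that selects the benzylic hydrogen whose replacement gives 2S.

## Route

Step 1
Reactants: 1 1-(2,4,6-trihydroxyphenyl)ethanone; 2 4-(benzyloxy)benzyl chloride
Product: 3 1-[4-(4-benzyloxybenzyloxy)-2,6-dihydroxyphenyl]ethanone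
Conditions: 2 (1.0 equiv), CsHCO3 (1.2 equiv), MeCN, 60 °C
Reagents that add atoms: none
Why: Williamson ether synthesis under a hydrogen carbonate base, which should ionise only the para hydroxyl, the most acidic and least hindered of the three; with one equivalent of the chloride the reaction should stop largely at the para mono-ether. The acetyl group lowers the C-nucleophilicity of the ring, so O-alkylation should dominate.

Step 2
Reactants: 3 1-[4-(4-benzyloxybenzyloxy)-2,6-dihydroxyphenyl]ethanone; 2 4-(benzyloxy)benzyl chloride
Product: 4 1-[2,4-bis(4-benzyloxybenzyloxy)-6-hydroxyphenyl]ethanone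
Conditions: 2 (1.05 equiv), K2CO3 (1.5 equiv), acetone, reflux
Reagents that add atoms: none
Why: Williamson ether synthesis; the two ortho hydroxyls of 3 are equivalent, and once one is alkylated the other is locked in a hydrogen bond to the carbonyl and reacts much more slowly, so the reaction should stop at the bis-ether.

Step 3
Reactants: 4 1-[2,4-bis(4-benzyloxybenzyloxy)-6-hydroxyphenyl]ethanone; 2 4-(benzyloxy)benzyl chloride
Product: 5 1-[2,4,6-tris(4-benzyloxybenzyloxy)phenyl]ethanone
Conditions: 2 (1.3 equiv), Cs2CO3 (1.5 equiv), Bu4NI (0.1 equiv), DMF, 60 °C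
Reagents that add atoms: none
Why: Williamson ether synthesis under forcing conditions; the cesium phenoxide in DMF and iodide catalysis should bring in the last, chelated hydroxyl. No acidic methylene is present yet, which is why all ethers are installed before the benzyl ketone is built.

Step 4
Reactants: 6 2-bromo-4-chlorophenol
Product: 7 2-bromo-1-tert-butoxy-4-chlorobenzene
Conditions: isobutene (excess), TfOH (5 mol%), CH2Cl2, −78 → −30 °C; Et3N quench
Reagents that add atoms: isobutene (2-methylpropene), CC(C)=C
Why: Acid-catalysed addition of the phenol to isobutene (capture of the tert-butyl cation by oxygen); at low temperature O-alkylation should be favoured over Friedel–Crafts tert-butylation of the halogen-deactivated ring. The resulting ether is inert to base and has no hydrogen on the carbon bound to oxygen.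

Step 5
Reactants: 5 1-[2,4,6-tris(4-benzyloxybenzyloxy)phenyl]ethanone; 7 2-bromo-1-tert-butoxy-4-chlorobenzene
Product: 8 2-(2-tert-butoxy-5-chlorophenyl)-1-[2,4,6-tris(4-benzyloxybenzyloxy)phenyl]ethanone
Conditions: Pd2(dba)3 (2 mol%), Xantphos (4.8 mol%), NaOtBu (2.2 equiv), toluene, 80 °C
Reagents that add atoms: none
Why: Palladium-catalysed α-arylation of a methyl ketone enolate; zerovalent palladium with Xantphos inserts into the C–Br bond and should leave the C–Cl bond untouched. The more acidic product is held as its enolate, which should prevent a second arylation.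

Step 6
Reactants: 8 2-(2-tert-butoxy-5-chlorophenyl)-1-[2,4,6-tris(4-benzyloxybenzyloxy)phenyl]ethanone
Product: 9 2-(2-tert-butoxy-5-chlorophenyl)-2-diazo-1-[2,4,6-tris(4-benzyloxybenzyloxy)phenyl]ethanone
Conditions: p-ABSA (1.5 equiv), DBU (2 equiv), MeCN, 0 °C → rt
Reagents that add atoms: 4-acetamidobenzenesulfonyl azide (p-ABSA), CC(=O)Nc1ccc(cc1)S(=O)(=O)N=[N+]=[N-]
Why: Regitz diazo transfer; DBU forms the enolate of the benzyl ketone, which attacks the terminal nitrogen of the sulfonyl azide, and the adduct fragments to the diazo ketone and the sulfonamide. The ethers and the aryl chloride are inert to DBU.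

Step 7
Reactants: 9 2-(2-tert-butoxy-5-chlorophenyl)-2-diazo-1-[2,4,6-tris(4-benzyloxybenzyloxy)phenyl]ethanone
Product: 11 (2S,3R)-3-(2-tert-butoxy-5-chlorophenyl)-2-(4-benzyloxyphenyl)-5,7-bis(4-benzyloxybenzyloxy)chroman-4-one, via cis-(2S,3S)-chromanone 10 (not isolated)
Conditions: Rh2(PTTL)4 (2 mol%, whichever enantiomer gives 2S), toluene, 0 °C → rt, slow addition of 9; then DBU (0.1 equiv), 0 °C; AcOH quench
Reagents that add atoms: none
Why: Dirhodium tetrakis(N-phthaloyl-tert-leucinate) takes nitrogen from 9 to give a donor–acceptor carbenoid at C3, which inserts into a benzylic C–H bond of an ortho 4-benzyloxybenzyl ether through a three-centre transition state with retention at that carbon, forming C2–C3. The closest known reaction is the dirhodium-carboxylate-catalysed intramolecular C–H insertion of ortho-alkoxyaryl α-diazo ketones next to the ether oxygen to give chroman-4-ones, which has also been run with chiral carboxylates. Ring C closes by C–C bond formation in a 1,6-insertion; a 1,5-insertion is impossible because that position is the ether oxygen, which has no hydrogen. C2 is set by the catalyst, which must choose between the two enantiotopic benzylic hydrogens. C3 is formed kinetically (10 where cis) and is then equilibrated through the enol by catalytic DBU to the diequatorial trans product 11. The step needs insertion to beat attack of the same ether oxygen on the carbenoid (oxonium ylide, then [1,2]-shift of the benzyl group); the less electrophilic donor–acceptor carbenoid, the hydridic C–H bond activated by both oxygen and the 4-benzyloxyphenyl ring, a bulky carboxylate catalyst and a non-coordinating solvent are meant to secure this. Site selectivity comes from the substrate: the two ortho ethers are interchanged by rotation about the aryl–carbonyl bond and give the same product, the para ether is out of reach, and the tert-butyl ether on ring B′ has no C–H on the carbon bound to oxygen, so no dihydrobenzofuran can form. The aryl chloride is inert.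

Step 8
Reactants: 12 1-(2,6-dihydroxy-4-methoxyphenyl)ethanone
Product: 13 1-(2-benzyloxy-6-hydroxy-4-methoxyphenyl)ethanone
Conditions: BnBr (1.05 equiv), K2CO3 (1.2 equiv), acetone, reflux
Reagents that add atoms: benzyl bromide, BrCc1ccccc1
Why: Williamson mono-benzylation; after the first alkylation the remaining hydroxyl is locked in a hydrogen bond to the carbonyl and reacts much more slowly, so the reaction should stop at the mono-ether.

Step 9
Reactants: 13 1-(2-benzyloxy-6-hydroxy-4-methoxyphenyl)ethanone
Product: 15 5-benzyloxy-7-methoxy-4H-chromen-4-one, via enaminone 14 (not isolated)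
Conditions: DMF-DMA, toluene, 100 °C; then conc. HCl, CH2Cl2, rt
Reagents that add atoms: N,N-dimethylformamide dimethyl acetal, COC(OC)N(C)C
Why: Condensation of the methyl ketone with the amide acetal gives enaminone 14, and acid then promotes 6-endo addition of the phenol and loss of dimethylamine (standard chromone annulation). The acetal carbon becomes C2 of the chromone.

Step 10
Reactants: 11 (2S,3R)-3-(2-tert-butoxy-5-chlorophenyl)-2-(4-benzyloxyphenyl)-5,7-bis(4-benzyloxybenzyloxy)chroman-4-one; 15 5-benzyloxy-7-methoxy-4H-chromen-4-one
Product: 17 (2S,3R)-3-[5-(5-benzyloxy-7-methoxy-4-oxo-4H-chromen-2-yl)-2-tert-butoxyphenyl]-2-(4-benzyloxyphenyl)-5,7-bis(4-benzyloxybenzyloxy)chroman-4-one, via chromon-2-ylzinc chloride 16 (not isolated)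
Conditions: 15 (1.6 equiv), TMPZnCl·LiCl (1.5 equiv), THF, 25 °C; then 11, Pd(OAc)2 (4 mol%), XPhos (8 mol%), THF, 50 °C
Reagents that add atoms: none
Why: Directed zincation followed by Negishi coupling; without a Lewis acid additive the zinc amide is expected to remove the most acidic chromone proton, at C2 next to the ring oxygen, and the alkenylzinc transmetalates to the arylpalladium chloride formed by oxidative addition of zerovalent palladium/XPhos into the C–Cl bond. The chromone is used in excess over the amide base so that no zinc amide is left to deprotonate C3 of the flavanone, and organozinc chlorides tolerate the ketone, so C2 and C3 should be untouched.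

Step 11
Reactants: 17 (2S,3R)-3-[5-(5-benzyloxy-7-methoxy-4-oxo-4H-chromen-2-yl)-2-tert-butoxyphenyl]-2-(4-benzyloxyphenyl)-5,7-bis(4-benzyloxybenzyloxy)chroman-4-one
Product: 18 (2S,3R)-5,7-dihydroxy-3-[2-hydroxy-5-(5-hydroxy-7-methoxy-4-oxo-4H-chromen-2-yl)phenyl]-2-(4-hydroxyphenyl)chroman-4-one
Conditions: BCl3 (1 M in CH2Cl2, excess), pentamethylbenzene (excess), CH2Cl2, −78 → −40 °C; MeOH quench
Reagents that add atoms: none
Why: Lewis-acid ether cleavage with a cation scavenger; BCl3 coordinates the ether oxygens, and the benzyl, 4-benzyloxybenzyl and tert-butyl cations are trapped by pentamethylbenzene or chloride before they can alkylate the phloroglucinol rings, while the O7 methyl ether, which is not peri to a carbonyl, should stay. Low temperature is meant to keep the C2–O1 bond from ionising, so both stereocentres are carried through unchanged.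

## Compound list

1 | 1-(2,4,6-trihydroxyphenyl)ethanone | CC(=O)c1c(O)cc(O)cc1O | starting material
2 | 4-(benzyloxy)benzyl chloride | ClCc1ccc(OCc2ccccc2)cc1 | starting material
3 | 1-[4-(4-benzyloxybenzyloxy)-2,6-dihydroxyphenyl]ethanone | CC(=O)c1c(O)cc(OCc2ccc(OCc3ccccc3)cc2)cc1O | intermediate
4 | 1-[2,4-bis(4-benzyloxybenzyloxy)-6-hydroxyphenyl]ethanone | CC(=O)c1c(O)cc(OCc2ccc(OCc3ccccc3)cc2)cc1OCc1ccc(OCc2ccccc2)cc1 | intermediate
5 | 1-[2,4,6-tris(4-benzyloxybenzyloxy)phenyl]ethanone | CC(=O)c1c(OCc2ccc(OCc3ccccc3)cc2)cc(OCc2ccc(OCc3ccccc3)cc2)cc1OCc1ccc(OCc2ccccc2)cc1 | intermediate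
6 | 2-bromo-4-chlorophenol | Oc1ccc(Cl)cc1Br | starting material
7 | 2-bromo-1-tert-butoxy-4-chlorobenzene | CC(C)(C)Oc1ccc(Cl)cc1Br | intermediate
8 | 2-(2-tert-butoxy-5-chlorophenyl)-1-[2,4,6-tris(4-benzyloxybenzyloxy)phenyl]ethanone | O=C(Cc1cc(Cl)ccc1OC(C)(C)C)c1c(OCc2ccc(OCc3ccccc3)cc2)cc(OCc2ccc(OCc3ccccc3)cc2)cc1OCc1ccc(OCc2ccccc2)cc1 | intermediate
9 | 2-(2-tert-butoxy-5-chlorophenyl)-2-diazo-1-[2,4,6-tris(4-benzyloxybenzyloxy)phenyl]ethanone | O=C(c1c(OCc2ccc(OCc3ccccc3)cc2)cc(OCc2ccc(OCc3ccccc3)cc2)cc1OCc1ccc(OCc2ccccc2)cc1)C(=[N+]=[N-])c1cc(Cl)ccc1OC(C)(C)C | intermediate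
10 | (2S,3S)-3-(2-tert-butoxy-5-chlorophenyl)-2-(4-benzyloxyphenyl)-5,7-bis(4-benzyloxybenzyloxy)chroman-4-one (2,3-cis) | CC(C)(C)Oc1ccc(Cl)cc1[C@@H]1C(=O)c2c(OCc3ccc(OCc4ccccc4)cc3)cc(OCc3ccc(OCc4ccccc4)cc3)cc2O[C@@H]1c1ccc(OCc2ccccc2)cc1 | intermediate
11 | (2S,3R)-3-(2-tert-butoxy-5-chlorophenyl)-2-(4-benzyloxyphenyl)-5,7-bis(4-benzyloxybenzyloxy)chroman-4-one (2,3-trans) | CC(C)(C)Oc1ccc(Cl)cc1[C@H]1C(=O)c2c(OCc3ccc(OCc4ccccc4)cc3)cc(OCc3ccc(OCc4ccccc4)cc3)cc2O[C@@H]1c1ccc(OCc2ccccc2)cc1 | intermediate
12 | 1-(2,6-dihydroxy-4-methoxyphenyl)ethanone | CC(=O)c1c(O)cc(OC)cc1O | starting material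
13 | 1-(2-benzyloxy-6-hydroxy-4-methoxyphenyl)ethanone | CC(=O)c1c(O)cc(OC)cc1OCc1ccccc1 | intermediate
14 | (E)-1-(2-benzyloxy-6-hydroxy-4-methoxyphenyl)-3-(dimethylamino)prop-2-en-1-one | CN(C)/C=C/C(=O)c1c(O)cc(OC)cc1OCc1ccccc1 | intermediate
15 | 5-benzyloxy-7-methoxy-4H-chromen-4-one | COc1cc(OCc2ccccc2)c2c(=O)ccoc2c1 | intermediate
16 | (5-benzyloxy-7-methoxy-4-oxo-4H-chromen-2-yl)zinc chloride | COc1cc(OCc2ccccc2)c2c(=O)cc([Zn]Cl)oc2c1 | intermediate
17 | (2S,3R)-3-[5-(5-benzyloxy-7-methoxy-4-oxo-4H-chromen-2-yl)-2-tert-butoxyphenyl]-2-(4-benzyloxyphenyl)-5,7-bis(4-benzyloxybenzyloxy)chroman-4-one | COc1cc(OCc2ccccc2)c2c(=O)cc(-c3ccc(OC(C)(C)C)c([C@H]4C(=O)c5c(OCc6ccc(OCc7ccccc7)cc6)cc(OCc6ccc(OCc7ccccc7)cc6)cc5O[C@@H]4c4ccc(OCc5ccccc5)cc4)c3)oc2c1 | intermediate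
18 | (2S,3R)-5,7-dihydroxy-3-[2-hydroxy-5-(5-hydroxy-7-methoxy-4-oxo-4H-chromen-2-yl)phenyl]-2-(4-hydroxyphenyl)chroman-4-one | COc1cc(O)c2c(=O)cc(-c3ccc(O)c([C@H]4C(=O)c5c(O)cc(O)cc5O[C@@H]4c4ccc(O)cc4)c3)oc2c1 | target

## Step count and least certain steps

Total: 11 steps. Longest linear sequence: 8 steps (1, 2, 3, 5, 6, 7, 10, 11). Steps 4, 8 and 9 prepare the two side fragments.

**Step 7 (key step).**
- Most likely failure: the ring A ether oxygen attacks the carbenoid to give a five-membered oxonium ylide, and the 4-benzyloxybenzyl group, a very good migrating group, then shifts to carbon. This Stevens pathway consumes the carbenoid without forming ring C.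
- Second failure: enantioselection at C2 is weak, because the two hindered aryl groups may keep the reacting methylene away from the chiral pocket.
- Third failure: the DBU equilibration opens ring C by E1cB elimination and erodes C2.
- Fallback: this sets out from 8 and returns at 11. MgBr2·OEt2 would remove one ether ortho to the carbonyl through chelation, giving 2-(2-tert-butoxy-5-chlorophenyl)-1-[2-hydroxy-4,6-bis(4-benzyloxybenzyloxy)phenyl]ethanone F1. Condensation of F1 with 4-(benzyloxy)benzaldehyde under piperidine in refluxing ethanol (Knoevenagel condensation, then intramolecular oxa-Michael addition) should give racemic trans-3-(2-tert-butoxy-5-chlorophenyl)-2-(4-benzyloxyphenyl)-5,7-bis(4-benzyloxybenzyloxy)chroman-4-one F2. Preparative chromatography on a chiral stationary phase would separate 11 from its (2R,3S)-enantiomer F3.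

**Step 10 (Negishi coupling).**
- Most likely failure: oxidative addition into the electron-rich aryl chloride is slow, so the mixture has to be heated. The liberated amine and the zinc species then epimerise C3 and, through opening of ring C, erode C2.
- Second failure: zincation of the chromone at C3 instead of C2 would give the wrong linkage, so the site must be confirmed on 15 before use.
- Fallback: the coupling is moved in front of the stereocentres; this sets out from 8 and returns at 17. Deoxybenzoin 8 has no stereocentre and can be coupled with 16 under the same catalyst at reflux to give 2-[2-tert-butoxy-5-(5-benzyloxy-7-methoxy-4-oxo-4H-chromen-2-yl)phenyl]-1-[2,4,6-tris(4-benzyloxybenzyloxy)phenyl]ethanone F4. Diazo transfer with p-ABSA and DBU would give 2-[2-tert-butoxy-5-(5-benzyloxy-7-methoxy-4-oxo-4H-chromen-2-yl)phenyl]-2-diazo-1-[2,4,6-tris(4-benzyloxybenzyloxy)phenyl]ethanone F5. Insertion with Rh2(PTTL)4 (the enantiomer that leads to the 2S series) and DBU equilibration of any (2S,3S)-cis diastereomer of 17 F6 would then give 17. In this variant the flavone is a spectator in the insertion and nothing but deprotection follows the stereocentres.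

**Step 11 (global deprotection).**
- Most likely failure: BCl3 bound to the C4 carbonyl and O5 turns O1 into a leaving group, the 4-oxygenated ring B stabilises the cation at C2, and ring C opens to a chalcone and recloses with loss of configuration at C2.
- Second failure: the 4-benzyloxybenzyl cation alkylates the phloroglucinol rings if the scavenger is outcompeted.
- Fallback: this sets out from 17 and returns at 18. Hydrogenolysis (H2, 10% Pd/C, THF/MeOH, rt) would remove all benzyl-type ethers under neutral conditions and give (2S,3R)-3-[2-tert-butoxy-5-(5-hydroxy-7-methoxy-4-oxo-4H-chromen-2-yl)phenyl]-5,7-dihydroxy-2-(4-hydroxyphenyl)chroman-4-one F7. Brief treatment with TFA in CH2Cl2 at 0 °C would then cleave the tert-butyl ether to give 18.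

**Step 5 (enolate arylation).**
- Most likely failure: the bulky ortho tert-butoxy group slows oxidative addition and reductive elimination, so that hydrodehalogenation of 7 and base-mediated self-condensation of 5 take over.
- Fallback: the same bond is made with reversed polarity; this sets out from 5 and 7 and returns at 8. Ketone 5 would be converted (TMSOTf, Et3N) into trimethyl({1-[2,4,6-tris(4-benzyloxybenzyloxy)phenyl]ethenyl}oxy)silane F8 and brominated with NBS to 2-bromo-1-[2,4,6-tris(4-benzyloxybenzyloxy)phenyl]ethanone F9. Bromide 7 would undergo bromine–lithium exchange (n-BuLi, THF, −78 °C) to (2-tert-butoxy-5-chlorophenyl)lithium F10 and transmetalation with ZnCl2 to (2-tert-butoxy-5-chlorophenyl)zinc chloride F11. A nickel-catalysed Negishi arylation of the α-bromo ketone (NiCl2·glyme, pybox ligand, THF, −20 °C) would join F9 and F11 to give 8.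

**Step 1 (para mono-alkylation).**
- Most likely failure: the three hydroxyls differ only moderately in acidity, so alkylation at an ortho oxygen and double alkylation accompany the para mono-ether and lower the amount of 3.
- Fallback: the order of the first two alkylations is made irrelevant; this sets out from 1 and 2 and returns at 4. With a little more than two equivalents of 2 and K2CO3 in refluxing acetone, both 3 and any regioisomeric 1-[2-(4-benzyloxybenzyloxy)-4,6-dihydroxyphenyl]ethanone F12 formed on the way should be carried on to the same bis-ether 4, because in either order the second alkylation leaves one chelated hydroxyl and stops there.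

## Further compounds

F1 | step 7 | 2-(2-tert-butoxy-5-chlorophenyl)-1-[2-hydroxy-4,6-bis(4-benzyloxybenzyloxy)phenyl]ethanone | O=C(Cc1cc(Cl)ccc1OC(C)(C)C)c1c(O)cc(OCc2ccc(OCc3ccccc3)cc2)cc1OCc1ccc(OCc2ccccc2)cc1
F2 | step 7 | racemic trans-3-(2-tert-butoxy-5-chlorophenyl)-2-(4-benzyloxyphenyl)-5,7-bis(4-benzyloxybenzyloxy)chroman-4-one (racemate; SMILES drawn for the 2S,3R form) | CC(C)(C)Oc1ccc(Cl)cc1[C@H]1C(=O)c2c(OCc3ccc(OCc4ccccc4)cc3)cc(OCc3ccc(OCc4ccccc4)cc3)cc2O[C@@H]1c1ccc(OCc2ccccc2)cc1
F3 | step 7 | (2R,3S)-3-(2-tert-butoxy-5-chlorophenyl)-2-(4-benzyloxyphenyl)-5,7-bis(4-benzyloxybenzyloxy)chroman-4-one | CC(C)(C)Oc1ccc(Cl)cc1[C@@H]1C(=O)c2c(OCc3ccc(OCc4ccccc4)cc3)cc(OCc3ccc(OCc4ccccc4)cc3)cc2O[C@H]1c1ccc(OCc2ccccc2)cc1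
F4 | step 10 | 2-[2-tert-butoxy-5-(5-benzyloxy-7-methoxy-4-oxo-4H-chromen-2-yl)phenyl]-1-[2,4,6-tris(4-benzyloxybenzyloxy)phenyl]ethanone | COc1cc(OCc2ccccc2)c2c(=O)cc(-c3ccc(OC(C)(C)C)c(CC(=O)c4c(OCc5ccc(OCc6ccccc6)cc5)cc(OCc5ccc(OCc6ccccc6)cc5)cc4OCc4ccc(OCc5ccccc5)cc4)c3)oc2c1
F5 | step 10 | 2-[2-tert-butoxy-5-(5-benzyloxy-7-methoxy-4-oxo-4H-chromen-2-yl)phenyl]-2-diazo-1-[2,4,6-tris(4-benzyloxybenzyloxy)phenyl]ethanone | COc1cc(OCc2ccccc2)c2c(=O)cc(-c3ccc(OC(C)(C)C)c(C(=[N+]=[N-])C(=O)c4c(OCc5ccc(OCc6ccccc6)cc5)cc(OCc5ccc(OCc6ccccc6)cc5)cc4OCc4ccc(OCc5ccccc5)cc4)c3)oc2c1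
F6 | step 10 | (2S,3S)-3-[5-(5-benzyloxy-7-methoxy-4-oxo-4H-chromen-2-yl)-2-tert-butoxyphenyl]-2-(4-benzyloxyphenyl)-5,7-bis(4-benzyloxybenzyloxy)chroman-4-one (2,3-cis) | COc1cc(OCc2ccccc2)c2c(=O)cc(-c3ccc(OC(C)(C)C)c([C@@H]4C(=O)c5c(OCc6ccc(OCc7ccccc7)cc6)cc(OCc6ccc(OCc7ccccc7)cc6)cc5O[C@@H]4c4ccc(OCc5ccccc5)cc4)c3)oc2c1
F7 | step 11 | (2S,3R)-3-[2-tert-butoxy-5-(5-hydroxy-7-methoxy-4-oxo-4H-chromen-2-yl)phenyl]-5,7-dihydroxy-2-(4-hydroxyphenyl)chroman-4-one | COc1cc(O)c2c(=O)cc(-c3ccc(OC(C)(C)C)c([C@H]4C(=O)c5c(O)cc(O)cc5O[C@@H]4c4ccc(O)cc4)c3)oc2c1
F8 | step 5 | trimethyl({1-[2,4,6-tris(4-benzyloxybenzyloxy)phenyl]ethenyl}oxy)silane | C=C(O[Si](C)(C)C)c1c(OCc2ccc(OCc3ccccc3)cc2)cc(OCc2ccc(OCc3ccccc3)cc2)cc1OCc1ccc(OCc2ccccc2)cc1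
F9 | step 5 | 2-bromo-1-[2,4,6-tris(4-benzyloxybenzyloxy)phenyl]ethanone | O=C(CBr)c1c(OCc2ccc(OCc3ccccc3)cc2)cc(OCc2ccc(OCc3ccccc3)cc2)cc1OCc1ccc(OCc2ccccc2)cc1
F10 | step 5 | (2-tert-butoxy-5-chlorophenyl)lithium | [Li]c1cc(Cl)ccc1OC(C)(C)C
F11 | step 5 | (2-tert-butoxy-5-chlorophenyl)zinc chloride | Cl[Zn]c1cc(Cl)ccc1OC(C)(C)C
F12 | step 1 | 1-[2-(4-benzyloxybenzyloxy)-4,6-dihydroxyphenyl]ethanone | CC(=O)c1c(O)cc(O)cc1OCc1ccc(OCc2ccccc2)cc1
A1 | alternative 1 | 2-(4-benzyloxy-3-bromophenyl)-5,7-dihydroxychromen-4-one | Oc1cc(O)c2c(=O)cc(-c3ccc(OCc4ccccc4)c(Br)c3)oc2c1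
A2 | alternative 1 | methyl 9-(4-benzyloxy-3-bromophenyl)-3,5,7,9-tetraoxononanoate | COC(=O)CC(=O)CC(=O)CC(=O)CC(=O)c1ccc(OCc2ccccc2)c(Br)c1
A3 | alternative 2 | (2S,3R)-5,7-bis(benzyloxy)-2-(4-benzyloxyphenyl)-3-[2-benzyloxy-5-(5-hydroxy-7-methoxy-4-oxo-4H-chromen-2-yl)phenyl]chroman-4-one | COc1cc(O)c2c(=O)cc(-c3ccc(OCc4ccccc4)c([C@H]4C(=O)c5c(OCc6ccccc6)cc(OCc6ccccc6)cc5O[C@@H]4c4ccc(OCc5ccccc5)cc4)c3)oc2c1
A4 | alternative 2 | 2-iodo-5-methoxybenzene-1,3-diol | COc1cc(O)c(I)c(O)c1
A5 | alternative 2 | (2S,3R)-5,7-bis(benzyloxy)-3-(2-benzyloxy-5-ethynylphenyl)-2-(4-benzyloxyphenyl)chroman-4-one | C#Cc1ccc(OCc2ccccc2)c([C@H]2C(=O)c3c(OCc4ccccc4)cc(OCc4ccccc4)cc3O[C@@H]2c2ccc(OCc3ccccc3)cc2)c1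
A6 | alternative 3 | (2S,3R)-5,7-bis(benzyloxy)-2-(4-benzyloxyphenyl)-3-[5-(5-benzyloxy-7-methoxy-4-oxo-4H-chromen-2-yl)-2-(pivaloyloxy)phenyl]chroman (2,3-trans flavan) | COc1cc(OCc2ccccc2)c2c(=O)cc(-c3ccc(OC(=O)C(C)(C)C)c([C@H]4Cc5c(OCc6ccccc6)cc(OCc6ccccc6)cc5O[C@@H]4c4ccc(OCc5ccccc5)cc4)c3)oc2c1
A7 | alternative 3 | 3,5-bis(benzyloxy)-2-(hydroxymethyl)phenol | OCc1c(O)cc(OCc2ccccc2)cc1OCc1ccccc1
A8 | alternative 3 | 5-benzyloxy-2-{3-[(E)-2-(4-benzyloxyphenyl)ethenyl]-4-(pivaloyloxy)phenyl}-7-methoxy-4H-chromen-4-one | COc1cc(OCc2ccccc2)c2c(=O)cc(-c3ccc(OC(=O)C(C)(C)C)c(/C=C/c4ccc(OCc5ccccc5)cc4)c3)oc2c1
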